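**1. The scale.** Units per chain is the measure: Z in chains over chains begun.

in all of them: Z 0.010 M (fed, over 80 min); J 2.00 mM; E 0.25 mM
- violet: time 4.0 h
- red: time 1.2 h

* which of the two ends with the longer chains by the average number of monomer units in a chain (chains begun, living or dead) ("neither" if they lie within 10 %) (violet / red / neither)
* average number of monomer units in a chain (chains begun, living or dead) at the end, violet
* average number of monomer units in a chain (chains begun, living or dead) at the end, red

- the average divides the monomer in chains by the number of chains begun, living and dead together
- percentages count the whole charge, also what has not yet gone in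
- run time (violet): 4.0 h

    Z + E → D + G (k1 = 15 M⁻¹ min⁻¹)
    Z + D → G + D, rate k2*[D]*[Z] (k2 = 68 M⁻¹ min⁻¹)
    J + Z → J.Z (k3 = 4.3 M⁻¹ min⁻¹)
    Z → Q (k4 = 0.0076 min⁻¹)

If each charged Z entered a chain and each E began one, the length would be 40.0. That is the zero of the scale, and losses are counted from it.

**2. Start.** With ends at the charge of E and J at its charge, each Z meets three pseudo-first-order rates. Growth runs at 0.0170 min⁻¹, faster than 0.00860 min⁻¹ into J.Z and 0.0076 min⁻¹ into Q. Their sum is 0.0332 min⁻¹, and growth over that sum gives 0.512: this is the chain share, the selectivity for chains, the fraction of consumed Z that enters G.

**3. What shifts it.** Ends start from zero and come from E, whose lifetime, reckoned at the standing [Z], is 17.7 min, shorter than the feed. By the same reckoning, the J term at the end of the feed stands at 0.274 of its starting value, and the share with full ends comes to 0.631. Ends below their full number pull the share the other way, and my reckoning keeps the starting share.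

**4. Ends.** In violet, 5.31 reckoned Z lifetimes follow the feed, so my reckoned length is 20.5. In red, 90.0 % of the charge is in, and feed over total rate gives a reckoned 37.7 % standing, so my reckoned length is 10.7. My violet figure comes out at nearly twice my red one.

**5. Forecast.** It names violet, with 22 for violet and 10.5 for red, and holds that by the end of violet “the monomer is essentially used up”. It stands above my violet figure and below my red one.

**6. Result.** The simulation gives violet, with 22.0 for violet and 10.3 for red.

The two flasks differ in time: red ends with Z at 39.8 % and G at 24.3 %, and left ten times as long it reaches 22.2. Violet ends with G at 54.9 % of the charge, above the starting chain share of 51.2 %. In the neighbouring flask, violet with 6.3 × 10⁻⁴ M of E, the starting chain share rises to 0.726 while the zero of the scale falls to 15.9, so the reckoned length is 11.5. That flask gives 11.8, with G at 71.4 %.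

The numbers of this flask are assumed.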